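In this closed, stirred vessel Q can leave to Z on its own, to J with E, or to L with J, and you want the share of J at the times asked.

| flask | Q | E | remark | time |
|---|---|---|---|---|
| delta | 1.6 M | 0.23 equiv | run made earlier |  |
| gamma | 1.6 M | 0.74 equiv | run made earlier |  |
| beta | 0.77 M | 0.60 equiv | run made earlier |  |
| dawn | 3.0 M | 0.300 equiv |  | 40 h |
| noon | 1.0 M | 1.20 equiv |  | 40 h |
| autumn | 0.40 M | 2.40 equiv |  | 40 h |
| winter | 0.80 M | 0.200 equiv |  | 40 h |
| summer | 1.6 M | 0.600 equiv |  | 40 h |

| run | time / h | J / % | Z / % |
|---|---|---|---|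
| delta | 4.00 | 9.4 | 58.2 |
| delta | 10.0 | 12.2 | 79.8 |
| delta | 20.0 | 10.5 | 83.9 |
| delta | 30.0 | 10.9 | 83.7 |
| delta | 40.0 | 10.6 | 84.0 |
| gamma | 3.00 | 27.1 | 41.9 |
| gamma | 6.00 | 32.6 | 54.5 |
| gamma | 12.0 | 34.5 | 59.6 |
| gamma | 20.0 | 35.0 | 62.3 |
| gamma | 40.0 | 33.8 | 60.7 |
| beta | 3.00 | 12.3 | 48.0 |
| beta | 6.00 | 16.7 | 65.3 |
| beta | 12.0 | 17.3 | 76.4 |
| beta | 20.0 | 17.0 | 77.8 |
| beta | 40.0 | 15.8 | 80.3 |

(readings scatter by 0.5 percentage points)

- percentages count the Q that a species holds: one L counts as two
- J is meant together with its G
- solid, in amounts per volume of the solution: G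
- what may be going on: Q + E <-> J; Q -> Z; Q + J -> L; G <-> J

- the flasks by share of J in all that became J or Z or L, highest first, at 40 h (dawn / noon / autumn / winter / summer)
- the same order at 6.0 d (dawn / noon / autumn / winter / summer)
- the share of J in all that became J or Z or L of the flask you put first, at 40 h
- the share of J in all that became J or Z or L of the flask you put last, at 40 h

If Q + E gives J and Q alone gives Z, Q cancels from the ratio of the two rates, so J formed per Z formed is a constant times the E present. With the way back and L set aside, the fraction of E left then falls as exp(−s·Z), Z in moles per litre. Work with that fraction left, and call s the split factor, a selectivity factor. Read it at 20.0 h, when Z has about levelled, taking what the balance lacks as L and E spent as J plus half of L. Delta gives 0.643 L mol⁻¹, gamma 0.678 L mol⁻¹ and beta 0.660 L mol⁻¹, so I carry the mean reading, 0.660 L mol⁻¹.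

Now bracket noon. If E stayed at its charge, the J path would take 44.2% of Q, and that is a ceiling. The rest, as Z, put through the fraction-left rule, gives a floor of 37.0%. That floor gives a new ceiling of 40.9%, and that ceiling a new floor of 38.8%. L eats J and also takes Q from the race, so I take off the whole of the widest gap, delta's 5.60%. My bracket for J in noon therefore runs from 33.2% to 40.9%.

The forecast, on the ground that “crystals cap dissolved J”, gave noon > autumn > summer > dawn > winter at 40 h and noon > summer > autumn > dawn > winter at 6.0 d, with 34% first and 6% last, the first inside my bracket.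

The flasks give noon > autumn > summer > dawn > winter and noon > summer > autumn > dawn > winter, with 37.0% for noon, inside the bracket, and 5.15% for winter.

    Q + E ⇌ J (K = 20.0 L mol⁻¹, k = 0.180 L mol⁻¹ h⁻¹)
    Q → Z (k = 0.250 h⁻¹)
    Q + J → L (k = 0.100 L mol⁻¹ h⁻¹)
    G ⇌ J, rate k4*(cs4 - [J]) while solid is left; crystals form when [J] > cs4 (solubility = 0.0820 M, k = 23.0 h⁻¹)

In noon the steps to Z and to J ran side by side while Q lasted, Q being down to 0.211% at 20.0 h, when Z of 58.3% puts the fraction of E left at 68.1% and the flask held 66.9%. In winter the same two steps ran while Q lasted, Q being down to 0.619% at 20.0 h, when Z of 91.0% puts the fraction of E left at 61.8% and the flask held 63.9%.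

The numbers in the tables were computed for substances that don't exist, and the scatter is random.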